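**Plan**
- Retrosynthesis (chroman numbering): C5–C6 of ring A is cut first. This unfolds the arene into a 1,3-diketone chain on C2 of a methyl 6,6-dimethyl-5,6-dihydro-4H-pyran-3-carboxylate. The later cuts are C6–acyl, C7–C8, O1–C2, C4–C4a and the aryl–prenyl bond of ring B.
- Enabling feature: ring A (C4a, C5, C6, C7, C8, C8a) is an acylphloroglucinol, a folded tetraketide with oxygen on C5, C7 and C8a and the acyl group on C6. The oxygen para to C6 is the pyran O1, so it can be fixed as an enol ether while C4a=C8a is still an alkene. That alkene holds the ester carbon (future C5) cis to the chain (C8) and leaves no hydrogen on C4a for an aldol fold.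
- Forward: the pyran ring is made first by prenylation of methyl acetoacetate and acid cycloisomerisation. The chain then grows from the pyran 2-methyl group by two Weinreb acylations (acetyl, then the ring-B-prenylated phloretic unit). Ring A closes last by Claisen cyclisation with aromatisation.
- Stereochemistry: none to set, because the target has no stereocentre and no stereogenic double bond.

Key step: step 7

Remark: because the target is achiral, the demand for a single enantiomer is met by the constitution alone. LDA and Mg(OMe)2 are taken as commercial solutions.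

**Step 1**
Reactants: 1 methyl acetoacetate; 2 prenyl bromide (1-bromo-3-methylbut-2-ene)
Product: 3 methyl 2-acetyl-5-methylhex-4-enoate (racemic, labile α-centre)
Conditions: NaH (1.0 equiv), THF, 0 °C; then 2 (0.95 equiv), 0 °C → rt
Reagents that add atoms: none
Why: Acetoacetic ester alkylation, in which the sodium enolate of 1 displaces the primary allylic bromide by SN2; a slight deficit of 2 should keep dialkylation low, and the racemic α-centre disappears in step 2.

**Step 2**
Reactants: 3 methyl 2-acetyl-5-methylhex-4-enoate
Product: 4 methyl 2,6,6-trimethyl-5,6-dihydro-4H-pyran-3-carboxylate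
Conditions: TfOH (10 mol %), CH2Cl2, 0 °C → rt
Reagents that add atoms: none
Why: Brønsted-acid-catalysed cycloisomerisation (intramolecular Markovnikov hydroalkoxylation), in which protonation of the trisubstituted alkene gives a tertiary cation that the enol oxygen of the acetyl group captures in a six-membered ring; this is known behaviour of α-prenyl β-keto esters, and the conjugated push–pull enol ether is the thermodynamic sink.

**Step 3**
Reactants: 4 methyl 2,6,6-trimethyl-5,6-dihydro-4H-pyran-3-carboxylate; 5 N-methoxy-N-methylacetamide
Product: 6 methyl 6,6-dimethyl-2-(2-oxopropyl)-5,6-dihydro-4H-pyran-3-carboxylate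
Conditions: LDA (1.1 equiv), THF, −78 °C; then 5, −78 → −20 °C; AcOH/THF quench
Reagents that add atoms: none
Why: Vinylogous (γ) deprotonation of a β-alkoxy enoate followed by Weinreb ketone synthesis, in which the ester carbonyl guides LDA to the cis 2-methyl group and the fully substituted α-carbon leaves only the γ-terminus free to attack, as with the lithium dienolates of 3-alkoxycrotonates and 6-methyl-1,3-dioxin-4-ones; the chelated tetrahedral adduct blocks double addition and proton transfer from the more acidic product.

**Step 4**
Reactants: 7 3-(4-hydroxyphenyl)propanoic acid (phloretic acid)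
Product: 8 3-(4-hydroxyphenyl)-N-methoxy-N-methylpropanamide
Conditions: MeNH(OMe)·HCl, EDC·HCl, N-methylmorpholine, CH2Cl2–DMF, 0 °C → rt
Reagents that add atoms: N,O-dimethylhydroxylamine hydrochloride, CNOC.Cl
Why: Carbodiimide amide coupling, in which the amine outcompetes the phenol for the O-acylisourea, so the phenol needs no protection.

**Step 5**
Reactants: 8 3-(4-hydroxyphenyl)-N-methoxy-N-methylpropanamide; 2 prenyl bromide
Product: 9 3-[4-hydroxy-3-(3-methylbut-2-en-1-yl)phenyl]-N-methoxy-N-methylpropanamide
Conditions: NaH (1.05 equiv), toluene, 0 °C → rt; then 2 (1.0 equiv), rt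
Reagents that add atoms: none
Why: Ortho C-alkylation of a phenoxide in a non-polar medium, in which the poorly solvated sodium phenoxide ion pair meets the allylic bromide through carbon rather than oxygen; the para position is blocked and the two ortho positions are equivalent, so a single C-prenyl isomer should result and be separable from O-alkylated material.

**Step 6**
Reactants: 6 methyl 6,6-dimethyl-2-(2-oxopropyl)-5,6-dihydro-4H-pyran-3-carboxylate; 9 3-[4-hydroxy-3-(3-methylbut-2-en-1-yl)phenyl]-N-methoxy-N-methylpropanamide
Product: 10 methyl 2-{6-[4-hydroxy-3-(3-methylbut-2-en-1-yl)phenyl]-2,4-dioxohexyl}-6,6-dimethyl-5,6-dihydro-4H-pyran-3-carboxylate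
Conditions: 6, LDA (3.3 equiv), THF, −78 → −40 °C; then 9, −78 → −10 °C; AcOH/THF quench at −78 °C
Reagents that add atoms: none
Why: Terminal acylation of a β-dicarbonyl-type dianion with a Weinreb amide, as practised on 6-(2-oxopropyl)-1,3-dioxin-4-ones, in which two equivalents of LDA deprotonate first the doubly activated ring-side methylene and then the terminal methyl group, a third holds the phenol of 9 as its lithium phenoxide, and the last-formed terminal carbanion attacks the amide; the first charge is delocalised into the ester, so the dianion should not close on itself, and the cold acid quench releases the diketone only in a non-basic medium.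

**Step 7**
Reactants: 10 methyl 2-{6-[4-hydroxy-3-(3-methylbut-2-en-1-yl)phenyl]-2,4-dioxohexyl}-6,6-dimethyl-5,6-dihydro-4H-pyran-3-carboxylate
Product: 12 1-(5,7-dihydroxy-2,2-dimethyl-3,4-dihydro-2H-chromen-6-yl)-3-[4-hydroxy-3-(3-methylbut-2-en-1-yl)phenyl]propan-1-one (the target), via triketone tautomer 11 (not isolated)
Conditions: Mg(OMe)2 (4 equiv), MeOH, reflux, Ar; then ice-cold 0.5 M HCl, EtOAc
Reagents that add atoms: none
Why: Proposed new method: magnesium methoxide ionises the side-chain 1,3-diketone, its central carbon (future C6) adds to the ester carbonyl (future C5), loss of methoxide gives the β-triketone 11, and two enolisations turn 11 into aromatic ring A, which is held irreversibly as its magnesium phenoxide chelate. The closest known reaction type is the Claisen (Dieckmann-type) cyclisation of 3,5,7-trioxo esters, and of the 2-pyranones derived from them, to acylphloroglucinols under alkoxide or Mg(OMe)2; not yet shown is a substrate whose 3-oxygen is a tetrasubstituted cyclic enol ether, but a neutral alkoxy donor should deactivate the ester less than the enolate oxygen that occupies this place in the known cases. The single ring closed is carbocycle A, by a 6-exo-trig attack that is allowed in both the enolexo and the enolendo sense, with the C4a=C8a double bond of the dihydropyran keeping ester and chain cis. No stereocentre is formed. The step needs C- over O-acylation and the Claisen over the aldol fold: C4a bears no hydrogen, so the resorcylate fold is closed, and lactonisation through the C7 enol oxygen to a 2-pyranone is reversed by methoxide, so material should drain through aromatisation, the only irreversible exit. O1 is already alkylated before the arene exists, so no choice among the three ring-A oxygens arises, and the basic medium with a brief cold work-up leaves the acid-sensitive ortho-prenylphenol of ring B untouched.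

**Compound list**
1 | methyl acetoacetate | COC(=O)CC(C)=O | starting material
2 | prenyl bromide (1-bromo-3-methylbut-2-ene) | CC(C)=CCBr | starting material
3 | methyl 2-acetyl-5-methylhex-4-enoate (racemic) | COC(=O)C(CC=C(C)C)C(C)=O | intermediate
4 | methyl 2,6,6-trimethyl-5,6-dihydro-4H-pyran-3-carboxylate | COC(=O)C1=C(C)OC(C)(C)CC1 | intermediate
5 | N-methoxy-N-methylacetamide | CON(C)C(C)=O | starting material
6 | methyl 6,6-dimethyl-2-(2-oxopropyl)-5,6-dihydro-4H-pyran-3-carboxylate | COC(=O)C1=C(CC(C)=O)OC(C)(C)CC1 | intermediate
7 | 3-(4-hydroxyphenyl)propanoic acid (phloretic acid) | O=C(O)CCc1ccc(O)cc1 | starting material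
8 | 3-(4-hydroxyphenyl)-N-methoxy-N-methylpropanamide | CON(C)C(=O)CCc1ccc(O)cc1 | intermediate
9 | 3-[4-hydroxy-3-(3-methylbut-2-en-1-yl)phenyl]-N-methoxy-N-methylpropanamide | CON(C)C(=O)CCc1ccc(O)c(CC=C(C)C)c1 | intermediate
10 | methyl 2-{6-[4-hydroxy-3-(3-methylbut-2-en-1-yl)phenyl]-2,4-dioxohexyl}-6,6-dimethyl-5,6-dihydro-4H-pyran-3-carboxylate | COC(=O)C1=C(CC(=O)CC(=O)CCc2ccc(O)c(CC=C(C)C)c2)OC(C)(C)CC1 | intermediate
11 | 6-{3-[4-hydroxy-3-(3-methylbut-2-en-1-yl)phenyl]propanoyl}-2,2-dimethyl-3,4-dihydro-2H-chromene-5,7(6H,8H)-dione (non-aromatic keto tautomer of 12, C6 labile, not isolated) | CC(C)=CCc1cc(CCC(=O)C2C(=O)CC3=C(CCC(C)(C)O3)C2=O)ccc1O | intermediate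
12 | 1-(5,7-dihydroxy-2,2-dimethyl-3,4-dihydro-2H-chromen-6-yl)-3-[4-hydroxy-3-(3-methylbut-2-en-1-yl)phenyl]propan-1-one | CC(C)=CCc1cc(CCC(=O)c2c(O)cc3c(c2O)CCC(C)(C)O3)ccc1O | target

**Total step count:** 7. **Longest linear sequence:** 5 (steps 1, 2, 3, 6, 7); the ring-B branch (steps 4, 5) joins at step 6.

**Steps most likely to fail**

**Step 7.**
- What may go wrong: slow addition of the stabilised diketonate to the donor-deactivated ester; diversion into lactonisation through the enol oxygen; exchange of the ring oxygen at C8a by methoxide through addition–elimination; retro-Claisen cleavage of the diketone.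
- The fallback sets out from 9 and returns at 12, and it buys ring A instead of building it.
- Phloroglucinol is condensed with isoprene over Amberlyst 15 to give 2,2-dimethylchroman-5,7-diol F1.
- MOMCl/iPr2NEt caps both phenols to give 5,7-bis(methoxymethoxy)-2,2-dimethylchroman F2.
- n-BuLi in THF at 0 °C lithiates F2 by directed ortho-metalation at C6, the position flanked by both MOM ethers.
- The aryllithium is added to 9, which has first been turned into its lithium phenoxide with LiHMDS. This Weinreb ketone synthesis gives 1-[5,7-bis(methoxymethoxy)-2,2-dimethylchroman-6-yl]-3-[4-hydroxy-3-(3-methylbut-2-en-1-yl)phenyl]propan-1-one F3.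
- Dilute HCl in MeOH at room temperature, a treatment that ortho-prenylphenols are known to tolerate, removes the two carbonyl-flanking MOM groups and gives 12.

**Step 6.**
- What may go wrong: incomplete second deprotonation; proton transfer from the enolisable amide to the dianion; self-closure of the dianion onto the ester.
- The fallback sets out from 9, uses 6 again and returns at 10. It replaces acylation by aldol addition and oxidation.
- TBSCl/imidazole converts 9 into 3-[4-(tert-butyldimethylsilyloxy)-3-(3-methylbut-2-en-1-yl)phenyl]-N-methoxy-N-methylpropanamide F4.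
- DIBAL-H at −78 °C reduces F4 to 3-[4-(tert-butyldimethylsilyloxy)-3-(3-methylbut-2-en-1-yl)phenyl]propanal F5.
- The far more electrophilic aldehyde intercepts the dianion of 6 at −78 °C. The product is the racemic methyl 2-{6-[4-(tert-butyldimethylsilyloxy)-3-(3-methylbut-2-en-1-yl)phenyl]-4-hydroxy-2-oxohexyl}-6,6-dimethyl-5,6-dihydro-4H-pyran-3-carboxylate F6.
- Dess–Martin periodinane oxidises the carbinol to the silylated diketone methyl 2-{6-[4-(tert-butyldimethylsilyloxy)-3-(3-methylbut-2-en-1-yl)phenyl]-2,4-dioxohexyl}-6,6-dimethyl-5,6-dihydro-4H-pyran-3-carboxylate F7.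
- Et3N·3HF in THF frees the phenol to give 10.

**Step 5.**
- What may go wrong: competing O-alkylation of the phenoxide and a second C-alkylation at the other ortho position.
- The fallback sets out from 8 and returns at 9. It delivers the prenyl group by a sigmatropic shift, so that only ortho carbon can be reached.
- 3-Chloro-3-methylbut-1-yne with catalytic CuCl2 and DBU in MeCN etherifies 8 to N-methoxy-N-methyl-3-{4-[(2-methylbut-3-yn-2-yl)oxy]phenyl}propanamide F8.
- Lindlar semihydrogenation of F8 gives N-methoxy-N-methyl-3-{4-[(2-methylbut-3-en-2-yl)oxy]phenyl}propanamide F9.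
- Heating F9 in toluene at 110 °C brings about the aromatic Claisen rearrangement to 9.

**Further compounds**
F1 | step 7 | 2,2-dimethylchroman-5,7-diol | CC1(C)CCc2c(O)cc(O)cc2O1
F2 | step 7 | 5,7-bis(methoxymethoxy)-2,2-dimethylchroman | COCOc1cc(OCOC)c2c(c1)OC(C)(C)CC2
F3 | step 7 | 1-[5,7-bis(methoxymethoxy)-2,2-dimethylchroman-6-yl]-3-[4-hydroxy-3-(3-methylbut-2-en-1-yl)phenyl]propan-1-one | COCOc1cc2c(c(OCOC)c1C(=O)CCc1ccc(O)c(CC=C(C)C)c1)CCC(C)(C)O2
F4 | step 6 | 3-[4-(tert-butyldimethylsilyloxy)-3-(3-methylbut-2-en-1-yl)phenyl]-N-methoxy-N-methylpropanamide | CON(C)C(=O)CCc1ccc(O[Si](C)(C)C(C)(C)C)c(CC=C(C)C)c1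
F5 | step 6 | 3-[4-(tert-butyldimethylsilyloxy)-3-(3-methylbut-2-en-1-yl)phenyl]propanal | O=CCCc1ccc(O[Si](C)(C)C(C)(C)C)c(CC=C(C)C)c1
F6 | step 6 | methyl 2-{6-[4-(tert-butyldimethylsilyloxy)-3-(3-methylbut-2-en-1-yl)phenyl]-4-hydroxy-2-oxohexyl}-6,6-dimethyl-5,6-dihydro-4H-pyran-3-carboxylate (racemic) | COC(=O)C1=C(CC(=O)CC(O)CCc2ccc(O[Si](C)(C)C(C)(C)C)c(CC=C(C)C)c2)OC(C)(C)CC1
F7 | step 6 | methyl 2-{6-[4-(tert-butyldimethylsilyloxy)-3-(3-methylbut-2-en-1-yl)phenyl]-2,4-dioxohexyl}-6,6-dimethyl-5,6-dihydro-4H-pyran-3-carboxylate | COC(=O)C1=C(CC(=O)CC(=O)CCc2ccc(O[Si](C)(C)C(C)(C)C)c(CC=C(C)C)c2)OC(C)(C)CC1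
F8 | step 5 | N-methoxy-N-methyl-3-{4-[(2-methylbut-3-yn-2-yl)oxy]phenyl}propanamide | CON(C)C(=O)CCc1ccc(OC(C)(C)C#C)cc1
F9 | step 5 | N-methoxy-N-methyl-3-{4-[(2-methylbut-3-en-2-yl)oxy]phenyl}propanamide | CON(C)C(=O)CCc1ccc(OC(C)(C)C=C)cc1
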